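A small charge, 0.14 M of each substrate hand with 0.280 M of single-handed reagent, gives you two substrate peaks, and you should read the gap between them.

all flasks: left-handed substrate 0.14 M; right-handed substrate 0.14 M

| flask | reagent | remark | time |
|---|---|---|---|
| south-west | 0.28 M | the very flask that is asked about, followed so far |  |
| flask | 0.280 M |  | 6.0 h |

south-west run (percent of the left-handed substrate and right-handed substrate together charged)

| time / min | left-handed substrate / % | right-handed substrate / % |
|---|---|---|
| 8.00 | 48.1 | 48.6 |
| 20.0 | 46.9 | 47.3 |
| 40.0 | 44.2 | 46.2 |
| 60.0 | 42.9 | 46.2 |
| 80.0 | 42.1 | 44.8 |
| 120 | 40.3 | 43.4 |

(readings scatter by 0.5 percentage points)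

- reagent is single-handed; left-handed substrate and right-handed substrate are mirror images of each other, charged as a racemate, each of them at the stated concentration
- what has gone into achiral form counts as reacted
- an excess is below zero if the other one leads
- the handed part of reagent does not stay in what it makes, so the products of the two hands are mirror images too

* part of the left-handed substrate and right-handed substrate charged together that has reacted at 6.0 h
* excess of left-handed product over right-handed product in the product at 6.0 h
* excess of right-handed substrate over left-handed substrate among what is left of the two at 6.0 h

This is a kinetic resolution, and the bench rule for it is a balance of hands. The substrates start level, so the rule counts each unit by which the right-handed substrate leads the left-handed as a unit of left-handed product over right-handed product; that is an assumption, namely that a product keeps its hand and that the achiral form draws evenly on the two substrate hands. After 120 min the south-west run shows a lead of 3.1 percentage points of the charge on a reacted fraction of 16.3%. Dividing the two gives 19.0%, the handed balance: lead over reacted fraction. That reading is my reckoning for eP.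

The rule has two borders. Two readings differ with a scatter of 0.71 points, so at 8.00 min the gap of 0.5 points is 0.704 of that scatter, against 4.37 at 120 min. And the asked time is 3.00 times the last reading, with no product peak among the readings, so that a product keeps its hand stays an assumption.

The forecast put c at 26%, eS at 6.5% and eP at 21%, above my 19.0%, remarking “Some material sits as achiral form”. The flask gives c 27.7%, eS 4.69% and eP 2.69%.

    reagent + left-handed substrate → left-handed product (k = 0.670 M⁻¹ h⁻¹)
    reagent + right-handed substrate → right-handed product (k = 0.390 M⁻¹ h⁻¹)
    left-handed substrate ⇌ achiral form (K = 0.0270, k = 0.150 h⁻¹)
    right-handed substrate ⇌ achiral form (K = 0.0270, k = 0.150 h⁻¹)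
    achiral form → waste (k = 0.120 h⁻¹)
    left-handed product ⇌ right-handed product (k = 0.360 h⁻¹)
    reagent ⇌ dormant form (K = 0.460, k = 0.120 h⁻¹)
    2 reagent → homo dimer (k = 0.900 M⁻¹ h⁻¹)

On this flask's own figures the balance, eS times the unreacted fraction over c, is 12.2%, and like 19.0% it stands far above the eP found. Left-handed product passes into right-handed product with a half-life of 1.9 h on its forward rate, while left-handed substrate at 6.00 h has a half-life of 24 h by its passing into left-handed product, and the two products then stand at 13.3% and 12.6%. In the neighbour flask with 0.11 M of reagent the balance gives 12.7%, and the computed eP there is 3.41%.

The readings were computed for substances that don't exist.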